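**Assumption:** the target (the natural product XH-14) has no stereocentre, so it is achiral and "single enantiomer" needs no stereocontrol; vanillin, dihydroconiferyl alcohol and the Ohira–Bestmann reagent are taken as commercial.

**Retrosynthetic overview**
1. Target 10 ⇐ removal of two acetates from 9 ⇐ Vilsmeier–Haack formylation at C3 of the 2-arylbenzofuran 7.
2. 7 ⇐ diacetylation of benzofuran diol 6.
3. 6 ⇐ one-pot Sonogashira coupling / 5-endo-dig annulation of o-iodophenol 4 with aryl alkyne 2; the furan ring is the only ring built, both benzene rings are bought.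
4. 4 ⇐ ortho-iodination of dihydroconiferyl alcohol 3; 2 ⇐ Ohira–Bestmann homologation of vanillin 1.

**Route**

Step 1
Reactants: 1 vanillin (4-hydroxy-3-methoxybenzaldehyde)
Product: 2 4-ethynyl-2-methoxyphenol
Conditions: Ohira–Bestmann reagent (1.3 equiv), K2CO3 (3 equiv), MeOH, rt, 16 h; aq. NH4Cl work-up
Reagents that add atoms: dimethyl (1-diazo-2-oxopropyl)phosphonate (Ohira–Bestmann reagent), COP(=O)(OC)C(=[N+]=[N-])C(C)=O
Why: Seyferth–Gilbert homologation in the Ohira–Bestmann form, in which the diazomethylphosphonate anion made by methanolysis olefinates the aldehyde and the diazoalkene loses N2 with a 1,2-H shift to the terminal alkyne; excess carbonate covers the acidic phenol and no stereocentre is formed.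

Step 2
Reactants: 3 dihydroconiferyl alcohol [4-(3-hydroxypropyl)-2-methoxyphenol]
Product: 4 4-(3-hydroxypropyl)-2-iodo-6-methoxyphenol
Conditions: I2 (1.05 equiv), KI, NaHCO3, THF/H2O, 0 °C to rt
Reagents that add atoms: iodine, II
Why: Electrophilic aromatic iodination through the phenoxide goes to the only free position ortho to OH (para is blocked by the side chain), and the primary alcohol is inert; no stereocentre is formed.

Step 3
Reactants: 4 4-(3-hydroxypropyl)-2-iodo-6-methoxyphenol; 2 4-ethynyl-2-methoxyphenol (1.2 equiv)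
Product: 6 4-[5-(3-hydroxypropyl)-7-methoxy-1-benzofuran-2-yl]-2-methoxyphenol, via o-alkynylphenol 5 (not isolated)
Conditions: PdCl2(PPh3)2 (3 mol%), CuI (5 mol%), Et3N (3 equiv), DMF, degassed, rt then 65 °C
Reagents that add atoms: none
Why: Sonogashira coupling followed in the same pot by Cu/Pd-promoted 5-endo-dig hydroalkoxylation of the o-alkynylphenol (Larock-type heteroannulation) builds the furan ring; free OH groups are tolerated and no stereocentre is formed.

Step 4
Reactants: 6 4-[5-(3-hydroxypropyl)-7-methoxy-1-benzofuran-2-yl]-2-methoxyphenol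
Product: 7 3-[2-(4-acetoxy-3-methoxyphenyl)-7-methoxy-1-benzofuran-5-yl]propyl acetate
Conditions: Ac2O (3 equiv), pyridine, DMAP (cat.), CH2Cl2, 0 °C to rt
Reagents that add atoms: acetic anhydride, CC(=O)OC(C)=O
Why: DMAP-catalysed O-acylation caps both OH groups so the Vilsmeier reagent cannot turn the primary alcohol into a formate or chloride, and the aryl acetate deactivates the 2-aryl ring towards formylation.

Step 5
Reactants: 7 3-[2-(4-acetoxy-3-methoxyphenyl)-7-methoxy-1-benzofuran-5-yl]propyl acetate
Product: 9 3-[2-(4-acetoxy-3-methoxyphenyl)-3-formyl-7-methoxy-1-benzofuran-5-yl]propyl acetate, via C3-iminium chloride 8 (not isolated)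
Conditions: POCl3 (3 equiv), DMF, 0 °C to 80 °C; then ice/H2O
Reagents that add atoms: N,N-dimethylformamide, CN(C)C=O; water, O
Why: Vilsmeier–Haack formylation (SEAr) attacks the enol-ether-like C3 of the 2-arylbenzofuran, its most nucleophilic position, and the iminium salt is hydrolysed to the aldehyde on aqueous work-up; acetates and methyl ethers survive.

Step 6
Reactants: 9 3-[2-(4-acetoxy-3-methoxyphenyl)-3-formyl-7-methoxy-1-benzofuran-5-yl]propyl acetate
Product: 10 2-(4-hydroxy-3-methoxyphenyl)-5-(3-hydroxypropyl)-7-methoxy-1-benzofuran-3-carbaldehyde (XH-14, target)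
Conditions: K2CO3 (2 equiv), MeOH, rt; then 1 M HCl to pH 4
Reagents that add atoms: none
Why: Base-mediated methanolysis (transesterification) removes the aryl and the alkyl acetate, while the non-enolisable aryl aldehyde is untouched; the product is achiral, so there is no stereocentre to set or scramble.

**Compound list**
1 | vanillin (4-hydroxy-3-methoxybenzaldehyde) | COc1cc(C=O)ccc1O | starting material
2 | 4-ethynyl-2-methoxyphenol | COc1cc(C#C)ccc1O | intermediate
3 | dihydroconiferyl alcohol [4-(3-hydroxypropyl)-2-methoxyphenol] | COc1cc(CCCO)ccc1O | starting material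
4 | 4-(3-hydroxypropyl)-2-iodo-6-methoxyphenol | COc1cc(CCCO)cc(I)c1O | intermediate
5 | 2-[(4-hydroxy-3-methoxyphenyl)ethynyl]-4-(3-hydroxypropyl)-6-methoxyphenol | COc1cc(C#Cc2cc(CCCO)cc(OC)c2O)ccc1O | intermediate (not isolated)
6 | 4-[5-(3-hydroxypropyl)-7-methoxy-1-benzofuran-2-yl]-2-methoxyphenol | COc1cc(-c2cc3cc(CCCO)cc(OC)c3o2)ccc1O | intermediate
7 | 3-[2-(4-acetoxy-3-methoxyphenyl)-7-methoxy-1-benzofuran-5-yl]propyl acetate | COc1cc(-c2cc3cc(CCCOC(C)=O)cc(OC)c3o2)ccc1OC(C)=O | intermediate
8 | N-{[2-(4-acetoxy-3-methoxyphenyl)-5-(3-acetoxypropyl)-7-methoxy-1-benzofuran-3-yl]methylidene}-N-methylmethanaminium chloride | COc1cc(-c2oc3c(OC)cc(CCCOC(C)=O)cc3c2C=[N+](C)C)ccc1OC(C)=O.[Cl-] | intermediate (not isolated)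
9 | 3-[2-(4-acetoxy-3-methoxyphenyl)-3-formyl-7-methoxy-1-benzofuran-5-yl]propyl acetate | COc1cc(-c2oc3c(OC)cc(CCCOC(C)=O)cc3c2C=O)ccc1OC(C)=O | intermediate
10 | 2-(4-hydroxy-3-methoxyphenyl)-5-(3-hydroxypropyl)-7-methoxy-1-benzofuran-3-carbaldehyde (XH-14) | COc1cc(-c2oc3c(OC)cc(CCCO)cc3c2C=O)ccc1O | target

**Totals**
Total step count: 6. Longest linear sequence: 5 steps (3 → 4 → 6 → 7 → 9 → 10; the branch from 1 is equally long).

**Three steps most likely to fail, with fallbacks**

Step 5 (Vilsmeier–Haack). The risk is competing formylation at C4 or C6 of the methoxy-activated benzo ring, or loss of an acetate. The fallback sets out from o-alkynylphenol 5, which is isolated when the coupling of step 3 is stopped at room temperature before annulation. Carbonylative annulation (PdI2–thiourea cat., CBr4, Cs2CO3, CO 1 atm, MeOH, 40 °C) places the C3 carbon unambiguously and gives methyl 2-(4-hydroxy-3-methoxyphenyl)-5-(3-hydroxypropyl)-7-methoxy-1-benzofuran-3-carboxylate F6. LiAlH4 in THF at 0 °C reduces the ester to 4-[3-(hydroxymethyl)-5-(3-hydroxypropyl)-7-methoxy-1-benzofuran-2-yl]-2-methoxyphenol F7. Activated MnO2 in acetone at rt oxidises only the benzylic-type alcohol, and the fallback comes back to the route at target 10.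

Step 3 (domino Sonogashira/annulation). The risk is slow oxidative addition into the electron-rich free iodophenol, Glaser dimerisation of 2, or incomplete ring closure. The fallback sets out from 4 and 2 and separates coupling from cyclisation. Ac2O/pyridine converts 4 into 3-(4-acetoxy-3-iodo-5-methoxyphenyl)propyl acetate F3 and 2 into 4-ethynyl-2-methoxyphenyl acetate F4. Sonogashira coupling at rt (PdCl2(PPh3)2, CuI, Et3N, THF) gives 3-{4-acetoxy-3-[(4-acetoxy-3-methoxyphenyl)ethynyl]-5-methoxyphenyl}propyl acetate F5. K2CO3 in MeOH/DMF at 65 °C then removes the acetates and the freed phenoxide closes the ring by anionic 5-endo-dig cyclisation, coming back to the route at 6.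

Step 2 (iodination). The risk is iodination para to OMe or di-iodination. The fallback sets out from 3 and uses directed ortho-metalation instead of SEAr. MOMCl/i-Pr2NEt in CH2Cl2 gives 2-methoxy-1-(methoxymethoxy)-4-[3-(methoxymethoxy)propyl]benzene F1. n-BuLi/TMEDA in THF at 0 °C lithiates ortho to the aryl OMOM group, and I2 at −78 °C gives 1-iodo-3-methoxy-2-(methoxymethoxy)-5-[3-(methoxymethoxy)propyl]benzene F2. HCl in MeOH at 40 °C removes both MOM groups and comes back to the route at 4.

**Further compounds**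
F1 | step 2 | 2-methoxy-1-(methoxymethoxy)-4-[3-(methoxymethoxy)propyl]benzene | COc1cc(CCCOCOC)ccc1OCOC
F2 | step 2 | 1-iodo-3-methoxy-2-(methoxymethoxy)-5-[3-(methoxymethoxy)propyl]benzene | COc1cc(CCCOCOC)cc(I)c1OCOC
F3 | step 3 | 3-(4-acetoxy-3-iodo-5-methoxyphenyl)propyl acetate | COc1cc(CCCOC(C)=O)cc(I)c1OC(C)=O
F4 | step 3 | 4-ethynyl-2-methoxyphenyl acetate | COc1cc(C#C)ccc1OC(C)=O
F5 | step 3 | 3-{4-acetoxy-3-[(4-acetoxy-3-methoxyphenyl)ethynyl]-5-methoxyphenyl}propyl acetate | COc1cc(C#Cc2cc(CCCOC(C)=O)cc(OC)c2OC(C)=O)ccc1OC(C)=O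
F6 | step 5 | methyl 2-(4-hydroxy-3-methoxyphenyl)-5-(3-hydroxypropyl)-7-methoxy-1-benzofuran-3-carboxylate | COC(=O)c1c(-c2ccc(O)c(OC)c2)oc2c(OC)cc(CCCO)cc12
F7 | step 5 | 4-[3-(hydroxymethyl)-5-(3-hydroxypropyl)-7-methoxy-1-benzofuran-2-yl]-2-methoxyphenol | COc1cc(-c2oc3c(OC)cc(CCCO)cc3c2CO)ccc1O
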